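**Retrosynthetic overview**
1. Target 22 comes from the C7' aryl ketone 19 by Corey–Bakshi–Shibata reduction at C7', desilylation and hydrogenolysis.
2. The strategy rests on the 3',4'-dioxygenated benzene ring (C1'–C6') being joined to C4 of ring A only through C7'. That ring is cut at C1'–C2' and C5'–C6' into the C2-symmetric diene 17 (C2'–C5', both oxygens in place) and the C1'≡C6' alkyne of the C7' ynone 15.
3. Ynone 15 comes from aldehyde 12 (ethynyl Grignard addition, oxidation), which comes from the ring A silyl ether 10.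
4. Ring A (O1, C2–C5) comes from acid-catalysed cyclodehydration of diol 9, made by aryllithium opening of lactone 5, made by trans alkylation of lactone 3 from (S)-paraconic acid 1, whose stereocentre becomes C4.
5. Ring order: lactone ring (present in 1), then ring A (step 6), then the catechol ring last (step 12).

Key step: step 12

Remark: ring A is numbered O1, C2 (guaiacyl), C3 (C9 arm), C4 (C7' arm), C5 in every intermediate, and the catechol ring is C1'–C6'; (S)-paraconic acid of high enantiomeric purity is assumed to be purchasable.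

**Route**

Step 1
Reactants: 1 (S)-paraconic acid
Product: 2 (R)-4-(hydroxymethyl)dihydrofuran-2(3H)-one
Conditions: BH3·SMe2, THF, 0 °C to rt; then MeOH
Reagents that add atoms: none
Why: Chemoselective borane reduction of a carboxylic acid in the presence of a lactone (acyloxyborane pathway); the stereocentre is untouched and only its descriptor changes through the priority rules.

Step 2
Reactants: 2 (R)-4-(hydroxymethyl)dihydrofuran-2(3H)-one
Product: 3 (S)-4-{[(tert-butyldiphenylsilyl)oxy]methyl}dihydrofuran-2(3H)-one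
Conditions: t-BuPh2SiCl, imidazole, CH2Cl2, 0 °C to rt
Reagents that add atoms: tert-butyl(chloro)diphenylsilane, CC(C)(C)[Si](Cl)(c1ccccc1)c1ccccc1
Why: Imidazole-promoted silylation of the primary alcohol, carried out at once on crude 2 so that acyl migration between the two CH2O arms on C4, which would racemise it, should have no time to occur.

Step 3
Reactants: 3 (S)-4-{[(tert-butyldiphenylsilyl)oxy]methyl}dihydrofuran-2(3H)-one
Product: 5 (3R,4S)-3-[(benzyloxy)methyl]-4-{[(tert-butyldiphenylsilyl)oxy]methyl}dihydrofuran-2(3H)-one, via lithium enolate 4 (not isolated)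
Conditions: LiN(SiMe3)2, THF, −78 °C; BnOCH2Cl, −78 to −40 °C
Reagents that add atoms: benzyl chloromethyl ether, ClCOCc1ccccc1
Why: Lactone enolate alkylation; the electrophile should approach the planar enolate anti to the bulky C4 silyloxymethyl group, which sets C3 trans to C4.

Step 4
Reactants: 5 (3R,4S)-3-[(benzyloxy)methyl]-4-{[(tert-butyldiphenylsilyl)oxy]methyl}dihydrofuran-2(3H)-one; 6 1-(benzyloxy)-4-bromo-2-methoxybenzene
Product: 8 (2R,3S)-1-[4-(benzyloxy)-3-methoxyphenyl]-2-[(benzyloxy)methyl]-3-{[(tert-butyldiphenylsilyl)oxy]methyl}-4-hydroxybutan-1-one, via aryllithium 7 (not isolated)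
Conditions: 6, n-BuLi, THF, −78 °C; then 5, −78 °C; AcOH quench at −78 °C
Reagents that add atoms: none
Why: Bromine–lithium exchange followed by single addition of the aryllithium to the lactone carbonyl; the cyclic lithium hemiketal alkoxide should persist at −78 °C and be protonated before it releases the ketone, so a second addition is not expected.

Step 5
Reactants: 8 (2R,3S)-1-[4-(benzyloxy)-3-methoxyphenyl]-2-[(benzyloxy)methyl]-3-{[(tert-butyldiphenylsilyl)oxy]methyl}-4-hydroxybutan-1-one
Product: 9 (2R,3S)-1-[4-(benzyloxy)-3-methoxyphenyl]-2-[(benzyloxy)methyl]-3-{[(tert-butyldiphenylsilyl)oxy]methyl}butane-1,4-diol (mixture of C1 epimers)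
Conditions: NaBH4, MeOH/THF, 0 °C
Reagents that add atoms: none
Why: Borohydride reduction of the aryl ketone; the configuration of the new carbinol does not matter because that carbon is ionised in step 6.

Step 6
Reactants: 9 (2R,3S)-1-[4-(benzyloxy)-3-methoxyphenyl]-2-[(benzyloxy)methyl]-3-{[(tert-butyldiphenylsilyl)oxy]methyl}butane-1,4-diol
Product: 10 (2S,3R,4S)-2-[4-(benzyloxy)-3-methoxyphenyl]-3-[(benzyloxy)methyl]-4-{[(tert-butyldiphenylsilyl)oxy]methyl}tetrahydrofuran
Conditions: camphorsulfonic acid (cat.), CH2Cl2, rt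
Reagents that add atoms: none
Why: Acid-catalysed SN1 cycloetherification: the p-alkoxybenzylic cation formed from either carbinol epimer is trapped by the primary hydroxyl in a 5-exo closure of ring A, and under reversible ionisation the aryl group should settle trans to the C3 arm, which sets C2 as S.

Step 7
Reactants: 10 (2S,3R,4S)-2-[4-(benzyloxy)-3-methoxyphenyl]-3-[(benzyloxy)methyl]-4-{[(tert-butyldiphenylsilyl)oxy]methyl}tetrahydrofuran
Product: 11 (2S,3R,4R)-2-[4-(benzyloxy)-3-methoxyphenyl]-3-[(benzyloxy)methyl]-4-(hydroxymethyl)tetrahydrofuran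
Conditions: Bu4NF, THF, rt
Reagents that add atoms: none
Why: Fluoride cleavage of the silicon–oxygen bond of the primary silyl ether; benzyl ethers and ring A are inert to fluoride.

Step 8
Reactants: 11 (2S,3R,4R)-2-[4-(benzyloxy)-3-methoxyphenyl]-3-[(benzyloxy)methyl]-4-(hydroxymethyl)tetrahydrofuran
Product: 12 (2S,3R,4S)-2-[4-(benzyloxy)-3-methoxyphenyl]-3-[(benzyloxy)methyl]tetrahydrofuran-4-carbaldehyde
Conditions: Dess–Martin periodinane, CH2Cl2, 0 °C to rt
Reagents that add atoms: none
Why: Dess–Martin oxidation of the primary alcohol under base-free conditions; C4 should not epimerise, the more so as its arm already sits in the favoured position trans to the C3 arm.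

Step 9
Reactants: 12 (2S,3R,4S)-2-[4-(benzyloxy)-3-methoxyphenyl]-3-[(benzyloxy)methyl]tetrahydrofuran-4-carbaldehyde; 13 ethynylmagnesium bromide
Product: 14 1-{(2S,3R,4S)-2-[4-(benzyloxy)-3-methoxyphenyl]-3-[(benzyloxy)methyl]tetrahydrofuran-4-yl}prop-2-yn-1-ol (mixture of C7' epimers)
Conditions: THF, −78 to 0 °C
Reagents that add atoms: none
Why: Grignard addition of the weakly basic alkynyl nucleophile to the aldehyde; both C7' epimers are carried on because C7' becomes a carbonyl in step 10.

Step 10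
Reactants: 14 1-{(2S,3R,4S)-2-[4-(benzyloxy)-3-methoxyphenyl]-3-[(benzyloxy)methyl]tetrahydrofuran-4-yl}prop-2-yn-1-ol
Product: 15 1-{(2S,3R,4S)-2-[4-(benzyloxy)-3-methoxyphenyl]-3-[(benzyloxy)methyl]tetrahydrofuran-4-yl}prop-2-yn-1-one
Conditions: Dess–Martin periodinane, CH2Cl2, 0 °C
Reagents that add atoms: none
Why: Dess–Martin oxidation of the secondary propargylic alcohol to the terminal ynone, which should be used promptly in step 12.

Step 11
Reactants: 16 2,3-butanedione
Product: 17 2,3-bis(tert-butyldimethylsilyloxy)buta-1,3-diene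
Conditions: t-BuMe2SiOTf, Et3N, CH2Cl2, 0 °C to rt
Reagents that add atoms: tert-butyldimethylsilyl trifluoromethanesulfonate, CC(C)(C)[Si](C)(C)OS(=O)(=O)C(F)(F)F
Why: Twofold soft enolisation and O-silylation of the 1,2-diketone gives the bis(silyl enol ether).

Step 12
Reactants: 15 1-{(2S,3R,4S)-2-[4-(benzyloxy)-3-methoxyphenyl]-3-[(benzyloxy)methyl]tetrahydrofuran-4-yl}prop-2-yn-1-one; 17 2,3-bis(tert-butyldimethylsilyloxy)buta-1,3-diene
Product: 19 [3,4-bis(tert-butyldimethylsilyloxy)phenyl]{(2S,3R,4S)-2-[4-(benzyloxy)-3-methoxyphenyl]-3-[(benzyloxy)methyl]tetrahydrofuran-4-yl}methanone, via cyclohexadiene cycloadduct 18 (not isolated)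
Conditions: 17 (3 equiv), toluene, 110 °C, sealed tube; then activated MnO2 (tetravalent manganese), same flask, rt to 60 °C
Reagents that add atoms: none
Why: A thermal Diels–Alder reaction of normal electron demand is expected: the electron-rich bis(silyloxy)diene 17 adds in a concerted [4+2] fashion across the electron-poor C1'≡C6' triple bond of ynone 15 to give the 1-acyl-4,5-bis(silyloxy)cyclohexa-1,4-diene 18. The six-membered carbocycle is closed intermolecularly through the two new bonds C1'–C2' and C5'–C6', and MnO2 then dehydrogenates the 1,4-diene, with aromatisation as the driving force. The closest known reaction type is the cycloaddition of 2,3-bis(silyloxy)butadienes to acetylenic ketones and esters followed by dehydrogenation to protected catechols. No stereocentre is formed; C4, alpha to the ketone, already carries its arm trans to the C3 arm and no base is present, so it should be retained. The step needs chemoselectivity for cycloaddition over oligomerisation of the ynone, which the excess of diene and the absence of Lewis acids and nucleophiles should secure. Regiochemistry does not arise, because the diene is C2-symmetric and the two oxygens must end at C3' and C4'.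

Step 13
Reactants: 19 [3,4-bis(tert-butyldimethylsilyloxy)phenyl]{(2S,3R,4S)-2-[4-(benzyloxy)-3-methoxyphenyl]-3-[(benzyloxy)methyl]tetrahydrofuran-4-yl}methanone
Product: 20 (R)-[3,4-bis(tert-butyldimethylsilyloxy)phenyl]{(2S,3R,4S)-2-[4-(benzyloxy)-3-methoxyphenyl]-3-[(benzyloxy)methyl]tetrahydrofuran-4-yl}methanol
Conditions: 2-methyl-CBS-oxazaborolidine (0.5 equiv) of the handedness that delivers 20, BH3·SMe2, THF, −20 °C; then MeOH
Reagents that add atoms: none
Why: Corey–Bakshi–Shibata reduction; the ketone should bind the ring boron with the aryl group as the larger substituent, and the enantiomer of the catalyst is chosen so that hydride from the nitrogen-bound borane reaches the face that gives the (R)-carbinol.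

Step 14
Reactants: 20 (R)-[3,4-bis(tert-butyldimethylsilyloxy)phenyl]{(2S,3R,4S)-2-[4-(benzyloxy)-3-methoxyphenyl]-3-[(benzyloxy)methyl]tetrahydrofuran-4-yl}methanol
Product: 21 4-[(R)-{(2S,3R,4S)-2-[4-(benzyloxy)-3-methoxyphenyl]-3-[(benzyloxy)methyl]tetrahydrofuran-4-yl}(hydroxy)methyl]benzene-1,2-diol
Conditions: Bu4NF, AcOH, THF, 0 °C, argon
Reagents that add atoms: none
Why: Fluoride cleavage of the two aryl silyl ethers; the acetic acid buffer keeps the catechol protonated, which should prevent autoxidation and quinone methide formation at C7'.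

Step 15
Reactants: 21 4-[(R)-{(2S,3R,4S)-2-[4-(benzyloxy)-3-methoxyphenyl]-3-[(benzyloxy)methyl]tetrahydrofuran-4-yl}(hydroxy)methyl]benzene-1,2-diol
Product: 22 (2S,3R,4S)-4-[(R)-(3,4-dihydroxyphenyl)(hydroxy)methyl]-2-(4-hydroxy-3-methoxyphenyl)-3-(hydroxymethyl)tetrahydrofuran (target)
Conditions: H2 (1 atm), Pd/C (zerovalent palladium on carbon), EtOAc/EtOH, rt, stopped when 21 is consumed
Reagents that add atoms: none
Why: Catalytic hydrogenolysis of the aryl and alkyl benzyl ethers; under neutral conditions at atmospheric pressure O-benzyl ethers should cleave faster than the benzylic C7'–OH and C2–O1 bonds.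

**Compound list**
1 | (S)-paraconic acid | O=C1OC[C@@H](C(=O)O)C1 | starting material
2 | (R)-4-(hydroxymethyl)dihydrofuran-2(3H)-one | O=C1OC[C@@H](CO)C1 | intermediate
3 | (S)-4-{[(tert-butyldiphenylsilyl)oxy]methyl}dihydrofuran-2(3H)-one | O=C1OC[C@@H](CO[Si](c2ccccc2)(c2ccccc2)C(C)(C)C)C1 | intermediate
4 | lithium enolate of 3 (not isolated) | [Li]OC1=C[C@H](CO[Si](c2ccccc2)(c2ccccc2)C(C)(C)C)CO1 | intermediate
5 | (3R,4S)-3-[(benzyloxy)methyl]-4-{[(tert-butyldiphenylsilyl)oxy]methyl}dihydrofuran-2(3H)-one | O=C1OC[C@@H](CO[Si](c2ccccc2)(c2ccccc2)C(C)(C)C)[C@@H]1COCc1ccccc1 | intermediate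
6 | 1-(benzyloxy)-4-bromo-2-methoxybenzene | COc1cc(Br)ccc1OCc1ccccc1 | starting material
7 | [4-(benzyloxy)-3-methoxyphenyl]lithium (not isolated) | COc1cc([Li])ccc1OCc1ccccc1 | intermediate
8 | (2R,3S)-1-[4-(benzyloxy)-3-methoxyphenyl]-2-[(benzyloxy)methyl]-3-{[(tert-butyldiphenylsilyl)oxy]methyl}-4-hydroxybutan-1-one | COc1cc(C(=O)[C@@H](COCc2ccccc2)[C@@H](CO)CO[Si](c2ccccc2)(c2ccccc2)C(C)(C)C)ccc1OCc1ccccc1 | intermediate
9 | (2R,3S)-1-[4-(benzyloxy)-3-methoxyphenyl]-2-[(benzyloxy)methyl]-3-{[(tert-butyldiphenylsilyl)oxy]methyl}butane-1,4-diol, C1 epimer mixture | COc1cc(C(O)[C@@H](COCc2ccccc2)[C@@H](CO)CO[Si](c2ccccc2)(c2ccccc2)C(C)(C)C)ccc1OCc1ccccc1 | intermediate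
10 | (2S,3R,4S)-2-[4-(benzyloxy)-3-methoxyphenyl]-3-[(benzyloxy)methyl]-4-{[(tert-butyldiphenylsilyl)oxy]methyl}tetrahydrofuran | COc1cc([C@H]2OC[C@@H](CO[Si](c3ccccc3)(c3ccccc3)C(C)(C)C)[C@@H]2COCc2ccccc2)ccc1OCc1ccccc1 | intermediate
11 | (2S,3R,4R)-2-[4-(benzyloxy)-3-methoxyphenyl]-3-[(benzyloxy)methyl]-4-(hydroxymethyl)tetrahydrofuran | COc1cc([C@H]2OC[C@@H](CO)[C@@H]2COCc2ccccc2)ccc1OCc1ccccc1 | intermediate
12 | (2S,3R,4S)-2-[4-(benzyloxy)-3-methoxyphenyl]-3-[(benzyloxy)methyl]tetrahydrofuran-4-carbaldehyde | COc1cc([C@H]2OC[C@@H](C=O)[C@@H]2COCc2ccccc2)ccc1OCc1ccccc1 | intermediate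
13 | ethynylmagnesium bromide | C#C[Mg]Br | starting material
14 | 1-{(2S,3R,4S)-2-[4-(benzyloxy)-3-methoxyphenyl]-3-[(benzyloxy)methyl]tetrahydrofuran-4-yl}prop-2-yn-1-ol, C7' epimer mixture | COc1cc([C@H]2OC[C@@H](C(O)C#C)[C@@H]2COCc2ccccc2)ccc1OCc1ccccc1 | intermediate
15 | 1-{(2S,3R,4S)-2-[4-(benzyloxy)-3-methoxyphenyl]-3-[(benzyloxy)methyl]tetrahydrofuran-4-yl}prop-2-yn-1-one | COc1cc([C@H]2OC[C@@H](C(=O)C#C)[C@@H]2COCc2ccccc2)ccc1OCc1ccccc1 | intermediate
16 | 2,3-butanedione | CC(=O)C(C)=O | starting material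
17 | 2,3-bis(tert-butyldimethylsilyloxy)buta-1,3-diene | C=C(O[Si](C)(C)C(C)(C)C)C(=C)O[Si](C)(C)C(C)(C)C | intermediate
18 | [4,5-bis(tert-butyldimethylsilyloxy)cyclohexa-1,4-dien-1-yl]{(2S,3R,4S)-2-[4-(benzyloxy)-3-methoxyphenyl]-3-[(benzyloxy)methyl]tetrahydrofuran-4-yl}methanone (not isolated) | COc1cc([C@H]2OC[C@@H](C(=O)C3=CCC(O[Si](C)(C)C(C)(C)C)=C(O[Si](C)(C)C(C)(C)C)C3)[C@@H]2COCc2ccccc2)ccc1OCc1ccccc1 | intermediate
19 | [3,4-bis(tert-butyldimethylsilyloxy)phenyl]{(2S,3R,4S)-2-[4-(benzyloxy)-3-methoxyphenyl]-3-[(benzyloxy)methyl]tetrahydrofuran-4-yl}methanone | COc1cc([C@H]2OC[C@@H](C(=O)c3ccc(O[Si](C)(C)C(C)(C)C)c(O[Si](C)(C)C(C)(C)C)c3)[C@@H]2COCc2ccccc2)ccc1OCc1ccccc1 | intermediate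
20 | (R)-[3,4-bis(tert-butyldimethylsilyloxy)phenyl]{(2S,3R,4S)-2-[4-(benzyloxy)-3-methoxyphenyl]-3-[(benzyloxy)methyl]tetrahydrofuran-4-yl}methanol | COc1cc([C@H]2OC[C@@H]([C@@H](O)c3ccc(O[Si](C)(C)C(C)(C)C)c(O[Si](C)(C)C(C)(C)C)c3)[C@@H]2COCc2ccccc2)ccc1OCc1ccccc1 | intermediate
21 | 4-[(R)-{(2S,3R,4S)-2-[4-(benzyloxy)-3-methoxyphenyl]-3-[(benzyloxy)methyl]tetrahydrofuran-4-yl}(hydroxy)methyl]benzene-1,2-diol | COc1cc([C@H]2OC[C@@H]([C@@H](O)c3ccc(O)c(O)c3)[C@@H]2COCc2ccccc2)ccc1OCc1ccccc1 | intermediate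
22 | (2S,3R,4S)-4-[(R)-(3,4-dihydroxyphenyl)(hydroxy)methyl]-2-(4-hydroxy-3-methoxyphenyl)-3-(hydroxymethyl)tetrahydrofuran | COc1cc([C@H]2OC[C@@H]([C@@H](O)c3ccc(O)c(O)c3)[C@@H]2CO)ccc1O | target

**Step count**
Total: 15 steps. Longest linear sequence: 14 steps (steps 1–10 and 12–15); the diene is made in one step (step 11) on a side branch.

**Steps most likely to fail**

Step 12 (cycloaddition and aromatisation). The cycloaddition may be slow because the 2,3-disubstituted diene is strained in its s-cis form, and the terminal ynone may oligomerise at the temperature needed. The cycloadduct may also aromatise by loss of silanol instead of hydrogen, which would remove one ring oxygen. The fallback sets out from aldehyde 12 and brings in the catechol ring ready-made. 4-Bromocatechol is silylated (t-BuMe2SiCl, imidazole, DMF) to 4-bromo-1,2-bis(tert-butyldimethylsilyloxy)benzene F1. Bromine–lithium exchange (n-BuLi, THF, −78 °C) gives [3,4-bis(tert-butyldimethylsilyloxy)phenyl]lithium F2, which is added to 12 at −78 °C to give the diaryl carbinol F3 as a mixture of C7' epimers. Dess–Martin oxidation of F3 in CH2Cl2 returns to the route at ketone 19.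

Step 13 (reduction at C7'). Facial selectivity may be poor, because the branched C4 substituent competes with the aryl group for the role of the larger group and the ring stereocentres may work against the catalyst. The fallback sets out from ketone 19. NaBH4 in MeOH/THF at 0 °C gives 20 together with its C7' epimer, the (7'S)-carbinol F4, and the two are separated by chromatography. F4 is inverted by a Mitsunobu reaction (benzoic acid, PPh3, diisopropyl azodicarboxylate, toluene, 0 °C) to the (7'R)-benzoate F5. The ester is then cleaved with (i-Bu)2AlH in CH2Cl2 at −78 °C, which leaves the aryl silyl ethers in place, and the route is rejoined at 20.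

Step 4 (aryllithium addition to the lactone). The hemiketal alkoxide may collapse early and the liberated ketone take up a second aryllithium, or the lactone may be enolised with erosion of C3. The fallback sets out from lactone 5. Reduction with (i-Bu)2AlH in toluene at −78 °C gives the lactol F6 (anomer mixture). Excess aryllithium 7 (THF, −78 to 0 °C) then adds to its open hydroxy aldehyde form, which has no second electrophilic site, to give diol 9 directly; the route is rejoined at 9 and step 5 is not needed.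

**Further compounds**
F1 | step 12 | 4-bromo-1,2-bis(tert-butyldimethylsilyloxy)benzene | CC(C)(C)[Si](C)(C)Oc1ccc(Br)cc1O[Si](C)(C)C(C)(C)C
F2 | step 12 | [3,4-bis(tert-butyldimethylsilyloxy)phenyl]lithium | [Li]c1ccc(O[Si](C)(C)C(C)(C)C)c(O[Si](C)(C)C(C)(C)C)c1
F3 | step 12 | [3,4-bis(tert-butyldimethylsilyloxy)phenyl]{(2S,3R,4S)-2-[4-(benzyloxy)-3-methoxyphenyl]-3-[(benzyloxy)methyl]tetrahydrofuran-4-yl}methanol, C7' epimer mixture | COc1cc([C@H]2OC[C@@H](C(O)c3ccc(O[Si](C)(C)C(C)(C)C)c(O[Si](C)(C)C(C)(C)C)c3)[C@@H]2COCc2ccccc2)ccc1OCc1ccccc1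
F4 | step 13 | (S)-[3,4-bis(tert-butyldimethylsilyloxy)phenyl]{(2S,3R,4S)-2-[4-(benzyloxy)-3-methoxyphenyl]-3-[(benzyloxy)methyl]tetrahydrofuran-4-yl}methanol | COc1cc([C@H]2OC[C@@H]([C@H](O)c3ccc(O[Si](C)(C)C(C)(C)C)c(O[Si](C)(C)C(C)(C)C)c3)[C@@H]2COCc2ccccc2)ccc1OCc1ccccc1
F5 | step 13 | (R)-[3,4-bis(tert-butyldimethylsilyloxy)phenyl]{(2S,3R,4S)-2-[4-(benzyloxy)-3-methoxyphenyl]-3-[(benzyloxy)methyl]tetrahydrofuran-4-yl}methyl benzoate | COc1cc([C@H]2OC[C@@H]([C@@H](OC(=O)c3ccccc3)c3ccc(O[Si](C)(C)C(C)(C)C)c(O[Si](C)(C)C(C)(C)C)c3)[C@@H]2COCc2ccccc2)ccc1OCc1ccccc1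
F6 | step 4 | (3R,4S)-3-[(benzyloxy)methyl]-4-{[(tert-butyldiphenylsilyl)oxy]methyl}tetrahydrofuran-2-ol, anomer mixture | OC1OC[C@@H](CO[Si](c2ccccc2)(c2ccccc2)C(C)(C)C)[C@@H]1COCc1ccccc1
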